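**Retrosynthetic overview**

1. The target comes from its tris-silyl ether by protecting-group exchange; that macrocycle comes from an acyclic bis-iodide by closing the ten-membered carbocycle at C3–C4, a nickel-mediated reductive union of two electrophilic carbons (primary iodide at C3, Z-alkenyl iodide at C4).
2. Enabling feature: the cis (4Z) C4=C5 bond of the ten-membered ring, whose C4 carries only methyl C15 and joins the unbranched, unfunctionalised C3H2–C2H2 bridge. C4 can therefore be an alkenyl iodide with iodine cis to C6 and C3 a primary iodide, while the fused butenolide ring (O–C6–C7=C11–C12) and sp2 C10 hold the chain ends close.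
3. The bis-iodide comes from a C8–C9 Hosomi–Sakurai union of a butenolide aldehyde (C4–C8, C11–C13, C15) with an allylsilane (C1–C3, C9, C10, C14), followed by oxidation and CBS reduction to set C8.
4. The aldehyde comes from a γ-hydroxy ynoate (vinylcuprate addition, formaldehyde trapping, lactonisation, vinyl cleavage); the ynoate from (Z)-3-iodobut-2-enal and methyl propiolate by asymmetric alkynylation (sets C6); the allylsilane from (S)-α-hydroxy-γ-butyrolactone (supplies C1).
5. Ring order: butenolide first (step 7), ten-membered carbocycle last (step 14).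

Key step: step 14

Remark: germacrane numbering (C1–C15) is used for all intermediates. The (S,S)-ProPhenol ligand in step 6 is assumed to direct the alkynyl group to the Si face of the aldehyde; the (R,R)-ligand is to be used if the sense proves opposite.

**Route**

Step 1
Reactants: 1 (S)-3-hydroxydihydrofuran-2(3H)-one
Product: 2 (S)-3-[(tert-butyldimethylsilyl)oxy]dihydrofuran-2(3H)-one
Conditions: TBSCl, imidazole, DMF, 23 °C
Reagents that add atoms: tert-butyldimethylsilyl chloride, C[Si](C)(Cl)C(C)(C)C
Why: Standard silylation of the secondary alcohol; the C1 stereocentre comes from the chiral pool and is not touched.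

Step 2
Reactants: 2 (S)-3-[(tert-butyldimethylsilyl)oxy]dihydrofuran-2(3H)-one
Product: 4 (S)-3-[(tert-butyldimethylsilyl)oxy]-4-[(trimethylsilyl)methyl]pent-4-en-1-ol, via bis(silylmethyl) carbinol 3 (not isolated)
Conditions: Me3SiCH2MgCl (4 equiv), anhydrous CeCl3 (4 equiv), THF, −78 to 0 °C; NH4Cl work-up; then silica gel, CH2Cl2, 23 °C
Reagents that add atoms: (trimethylsilyl)methylmagnesium chloride, C[Si](C)(C)C[Mg]Cl
Why: Double addition of the non-basic organocerium reagent to the lactone carbonyl followed by acid-promoted Peterson elimination gives the 2-substituted allylsilane (C9, C10, C14) without enolising C1; the cold quench is meant to suppress O-to-O silyl migration.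

Step 3
Reactants: 4 (S)-3-[(tert-butyldimethylsilyl)oxy]-4-[(trimethylsilyl)methyl]pent-4-en-1-ol
Product: 5 (S)-tert-butyl({5-iodo-2-[(trimethylsilyl)methyl]pent-1-en-3-yl}oxy)dimethylsilane
Conditions: PPh3, imidazole, I2 (premixed), CH2Cl2, 0 °C
Reagents that add atoms: iodine, II
Why: Appel-type (Garegg–Samuelsson) iodination of the primary alcohol through the alkoxyphosphonium salt; premixing phosphine and iodine leaves no free iodine to attack the allylsilane.

Step 4
Reactants: 6 but-2-yn-1-ol
Product: 8 (Z)-3-iodobut-2-en-1-ol, via cyclic alkenylalanate 7 (not isolated)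
Conditions: NaAlH2(OCH2CH2OCH3)2, THF, 0 to 23 °C; then I2, THF, −78 to 0 °C
Reagents that add atoms: iodine, II
Why: Hydroxyl-directed trans-hydroalumination delivers hydride to C5 and aluminium to C4 inside a five-membered oxaluminacycle, so iodinolysis with retention places iodine cis to C6 and fixes the 4Z geometry of the target.

Step 5
Reactants: 8 (Z)-3-iodobut-2-en-1-ol
Product: 9 (Z)-3-iodobut-2-enal
Conditions: activated MnO2, CH2Cl2, 23 °C
Reagents that add atoms: none
Why: Chemoselective MnO2 oxidation of the allylic alcohol under neutral conditions; the enal is used at once to avoid Z to E isomerisation.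

Step 6
Reactants: 9 (Z)-3-iodobut-2-enal; 10 methyl propiolate
Product: 11 methyl (4R,5Z)-4-hydroxy-6-iodohept-5-en-2-ynoate
Conditions: (S,S)-ProPhenol (20 mol%), Zn(CH3)2 (3 equiv), toluene, 4 °C
Reagents that add atoms: none
Why: Catalytic asymmetric alkynylation with a dinuclear zinc–ProPhenol catalyst: the zinc alkynide formed from 10 and dimethylzinc adds to the Si face of the enal inside the chiral pocket and sets C6 as R (catalyst control).

Step 7
Reactants: 11 methyl (4R,5Z)-4-hydroxy-6-iodohept-5-en-2-ynoate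
Product: 13 (5R)-3-(hydroxymethyl)-5-[(Z)-2-iodoprop-1-en-1-yl]-4-vinylfuran-2(5H)-one, via open-chain hydroxy ester 12 (not isolated)
Conditions: CH2=CHMgBr (5 equiv), CuI (2.5 equiv), THF/Et2O, −78 °C; then monomeric formaldehyde (from cracked paraformaldehyde) in THF, −78 to −40 °C; NH4Cl; then PPTS (cat.), CH2Cl2, 23 °C
Reagents that add atoms: vinylmagnesium bromide, C=C[Mg]Br; formaldehyde, C=O
Why: Tandem conjugate addition–aldol–lactonisation: syn-carbocupration puts vinyl on C7 and copper on C11, the alkenylcopper (allenolate) is trapped at C11 by formaldehyde in the manner of an anionic Morita–Baylis–Hillman three-component coupling, and the C6 alkoxide, held cis to the ester by the syn addition, closes the butenolide without touching C6.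

Step 8
Reactants: 13 (5R)-3-(hydroxymethyl)-5-[(Z)-2-iodoprop-1-en-1-yl]-4-vinylfuran-2(5H)-one
Product: 14 (5R)-5-[(Z)-2-iodoprop-1-en-1-yl]-3-{[(triethylsilyl)oxy]methyl}-4-vinylfuran-2(5H)-one
Conditions: TESCl, imidazole, CH2Cl2, 0 °C
Reagents that add atoms: chlorotriethylsilane, CC[Si](Cl)(CC)CC
Why: Silylation of the primary allylic alcohol, which would otherwise form a cyclic hemiacetal with the C8 aldehyde made in step 9.

Step 9
Reactants: 14 (5R)-5-[(Z)-2-iodoprop-1-en-1-yl]-3-{[(triethylsilyl)oxy]methyl}-4-vinylfuran-2(5H)-one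
Product: 16 (2R)-2-[(Z)-2-iodoprop-1-en-1-yl]-5-oxo-4-{[(triethylsilyl)oxy]methyl}-2,5-dihydrofuran-3-carbaldehyde, via vicinal diol 15 (not isolated)
Conditions: OsO4 (2 mol%), NaIO4 (4 equiv), 2,6-lutidine, dioxane/H2O, 23 °C
Reagents that add atoms: osmium tetroxide, O=[Os](=O)(=O)=O; sodium periodate, [Na+].[O-][I](=O)(=O)=O
Why: Lemieux–Johnson cleavage: OsO4 dihydroxylates the terminal vinyl group (the most accessible alkene; the iodoalkene and the tetrasubstituted butenolide bond are deactivated) and periodate cleaves the diol to the C8 aldehyde.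

Step 10
Reactants: 16 (2R)-2-[(Z)-2-iodoprop-1-en-1-yl]-5-oxo-4-{[(triethylsilyl)oxy]methyl}-2,5-dihydrofuran-3-carbaldehyde; 5 (S)-tert-butyl({5-iodo-2-[(trimethylsilyl)methyl]pent-1-en-3-yl}oxy)dimethylsilane
Product: 17 (5R)-4-[(4S)-4-[(tert-butyldimethylsilyl)oxy]-1-hydroxy-6-iodo-3-methylidenehexyl]-5-[(Z)-2-iodoprop-1-en-1-yl]-3-{[(triethylsilyl)oxy]methyl}furan-2(5H)-one (both C8 epimers)
Conditions: BF3·OEt2 (1.2 equiv), CH2Cl2, −78 °C
Reagents that add atoms: none
Why: Hosomi–Sakurai allylation: the BF3-activated aldehyde is attacked by the γ-carbon of the 2-substituted allylsilane (anti SE2′ via a β-silyl cation), which forms C8–C9 and unveils the C10(14) methylene; C8 is formed as a mixture of epimers that is corrected in steps 11 and 12.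

Step 11
Reactants: 17 (both C8 epimers)
Product: 18 (5R)-4-[(4S)-4-[(tert-butyldimethylsilyl)oxy]-6-iodo-3-methylidenehexanoyl]-5-[(Z)-2-iodoprop-1-en-1-yl]-3-{[(triethylsilyl)oxy]methyl}furan-2(5H)-one
Conditions: Dess–Martin periodinane, NaHCO3, CH2Cl2, 0 °C
Reagents that add atoms: none
Why: Dess–Martin oxidation under buffered, non-enolising conditions converts both C8 epimers into one ketone; the iodides, silyl ethers and butenolide are inert.

Step 12
Reactants: 18 (C8 ketone)
Product: 19 (5R)-4-[(1S,4S)-4-[(tert-butyldimethylsilyl)oxy]-1-hydroxy-6-iodo-3-methylidenehexyl]-5-[(Z)-2-iodoprop-1-en-1-yl]-3-{[(triethylsilyl)oxy]methyl}furan-2(5H)-one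
Conditions: (R)-2-methyl-CBS-oxazaborolidine (1 equiv), catecholborane (2 equiv), toluene, −78 °C
Reagents that add atoms: none
Why: Corey–Bakshi–Shibata reduction: the ketone binds to the (R)-oxazaborolidine with the branched sp2 carbon C7 as the large group, and catecholborane (which does not hydroborate the alkenes at −78 °C) delivers hydride to give 8S under catalyst control.

Step 13
Reactants: 19 (8S alcohol)
Product: 20 (5R)-4-[(1S,4S)-4-[(tert-butyldimethylsilyl)oxy]-6-iodo-3-methylidene-1-[(triethylsilyl)oxy]hexyl]-5-[(Z)-2-iodoprop-1-en-1-yl]-3-{[(triethylsilyl)oxy]methyl}furan-2(5H)-one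
Conditions: TESOTf, 2,6-lutidine, CH2Cl2, −78 °C
Reagents that add atoms: triethylsilyl trifluoromethanesulfonate, CC[Si](CC)(CC)OS(=O)(=O)C(F)(F)F
Why: Silylation of the hindered secondary alcohol with the silyl triflate; a silyl ether (not the final acetate) is used at C8 because allylic esters could ionise with low-valent nickel in step 14.

Step 14
Reactants: 20 (acyclic bis-iodide)
Product: 21 (1S,4Z,6R,8S)-1-[(tert-butyldimethylsilyl)oxy]-8,13-bis[(triethylsilyl)oxy]germacra-4,7(11),10(14)-trien-12,6-olide
Conditions: NiBr2(CH3OCH2CH2OCH3) (0.5 equiv), 4,4′-di-tert-butyl-2,2′-bipyridine (0.6 equiv), Mn powder (5 equiv), DMA, 30 °C, 20 added over 12 h by syringe pump (final 2 mM)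
Reagents that add atoms: none
Why: Proposed new method: zerovalent nickel (from the divalent nickel bromide and Mn) inserts selectively into the C(sp2)–I bond at C4 with retention of the Z geometry, the reduced alkenylnickel abstracts iodine from the C3–I terminus of the same molecule, and the primary C3 radical recombines at nickel to give an eleven-membered C4–Ni–C3 nickelacycle that contracts by C(sp2)–C(sp3) reductive elimination; the closest known reaction type is the intermolecular nickel-catalysed reductive cross-electrophile coupling of alkenyl halides with primary alkyl halides and its ring-forming variants for five- to seven-membered rings, here extended to a ten-membered carbocycle. The ring closed is the ten-membered carbocycle C1–C10, and the closure is a ring contraction at the metal and not an attack on a π bond, so exo and endo rules do not apply. No stereocentre is created: C1, C6 and C8 are remote from the reacting carbons, the medium is neutral so the acidic C6–H of the butenolide is not at risk, and the 4Z geometry is inherited from the alkenyl iodide made in step 4. The step needs cyclisation over oligomerisation and cross- over homo-coupling: the first should be secured by slow addition into a dilute suspension and by the preorganisation that the cis C4=C5 bond, the fused butenolide (C6, C7) and sp2 C10 impose on the chain, the second by the different activation modes of the two iodides (two-electron oxidative addition at sp2 carbon, halogen-atom abstraction at sp3 carbon). Silyl ethers in place of acetates at C8 and C13 keep allylic C–O ionisation by low-valent nickel out of the picture.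

Step 15
Reactants: 21 (tris-silyl macrocycle)
Product: 22 (1S,4Z,6R,8S)-1-[(tert-butyldimethylsilyl)oxy]-8,13-dihydroxygermacra-4,7(11),10(14)-trien-12,6-olide
Conditions: PPTS (0.3 equiv), MeOH/CH2Cl2, 0 °C
Reagents that add atoms: none
Why: Acid-catalysed methanolysis removes the primary and the secondary triethylsilyl ether much faster than the secondary tert-butyldimethylsilyl ether at C1; a 12,8-lactone cannot form because C8 is trans to C12 across C7=C11.

Step 16
Reactants: 22 (8,13-diol)
Product: 23 (1S,4Z,6R,8S)-8,13-diacetoxy-1-[(tert-butyldimethylsilyl)oxy]germacra-4,7(11),10(14)-trien-12,6-olide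
Conditions: Ac2O, pyridine, DMAP (cat.), CH2Cl2, 0 °C
Reagents that add atoms: acetic anhydride, CC(=O)OC(C)=O
Why: DMAP-catalysed acylation of the primary C13 and secondary C8 hydroxyls; the mild amine base at 0 °C should not deprotonate C6–H.

Step 17
Reactants: 23 (diacetate silyl ether)
Product: 24 8α,13-diacetoxy-1α-hydroxygermacra-4,7(11),10(14)-trien-6α,12-olide (1S,4Z,6R,8S)
Conditions: HF·pyridine, pyridine/THF, 0 to 23 °C
Reagents that add atoms: none
Why: Fluoride-mediated desilylation under buffered, weakly acidic conditions should free the C1 allylic alcohol without acetate migration, loss of the C13 acetate or epimerisation at C6.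

**Compound list**

1 | (S)-3-hydroxydihydrofuran-2(3H)-one | O=C1OCC[C@@H]1O | starting material
2 | (S)-3-[(tert-butyldimethylsilyl)oxy]dihydrofuran-2(3H)-one | O=C1OCC[C@@H]1O[Si](C)(C)C(C)(C)C | intermediate
3 | (S)-3-[(tert-butyldimethylsilyl)oxy]-5-(trimethylsilyl)-4-[(trimethylsilyl)methyl]pentane-1,4-diol | OCC[C@@H](C(O)(C[Si](C)(C)C)C[Si](C)(C)C)O[Si](C)(C)C(C)(C)C | intermediate (not isolated)
4 | (S)-3-[(tert-butyldimethylsilyl)oxy]-4-[(trimethylsilyl)methyl]pent-4-en-1-ol | OCC[C@@H](C(=C)C[Si](C)(C)C)O[Si](C)(C)C(C)(C)C | intermediate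
5 | (S)-tert-butyl({5-iodo-2-[(trimethylsilyl)methyl]pent-1-en-3-yl}oxy)dimethylsilane | ICC[C@@H](C(=C)C[Si](C)(C)C)O[Si](C)(C)C(C)(C)C | intermediate
6 | but-2-yn-1-ol | CC#CCO | starting material
7 | sodium 2,2-bis(2-methoxyethoxy)-3-methyl-2,5-dihydro-1,2-oxaluminol-2-uide (cyclic alkenylalanate) | [Na+].CC1=CCO[Al-]1(OCCOC)OCCOC | intermediate (not isolated)
8 | (Z)-3-iodobut-2-en-1-ol | C/C(I)=C/CO | intermediate
9 | (Z)-3-iodobut-2-enal | C/C(I)=C/C=O | intermediate
10 | methyl propiolate | C#CC(=O)OC | starting material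
11 | methyl (4R,5Z)-4-hydroxy-6-iodohept-5-en-2-ynoate | O[C@@H](C#CC(=O)OC)/C=C(/C)I | intermediate
12 | methyl (2Z)-3-[(1R,2Z)-1-hydroxy-3-iodobut-2-en-1-yl]-2-(hydroxymethyl)penta-2,4-dienoate | COC(=O)/C(CO)=C(/C=C)[C@H](O)/C=C(/C)I | intermediate (not isolated)
13 | (5R)-3-(hydroxymethyl)-5-[(Z)-2-iodoprop-1-en-1-yl]-4-vinylfuran-2(5H)-one | C=CC1=C(CO)C(=O)O[C@@H]1/C=C(/C)I | intermediate
14 | (5R)-5-[(Z)-2-iodoprop-1-en-1-yl]-3-{[(triethylsilyl)oxy]methyl}-4-vinylfuran-2(5H)-one | C=CC1=C(CO[Si](CC)(CC)CC)C(=O)O[C@@H]1/C=C(/C)I | intermediate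
15 | (5R)-4-(1,2-dihydroxyethyl)-5-[(Z)-2-iodoprop-1-en-1-yl]-3-{[(triethylsilyl)oxy]methyl}furan-2(5H)-one (mixture at the new carbinol carbon) | OCC(O)C1=C(CO[Si](CC)(CC)CC)C(=O)O[C@@H]1/C=C(/C)I | intermediate (not isolated)
16 | (2R)-2-[(Z)-2-iodoprop-1-en-1-yl]-5-oxo-4-{[(triethylsilyl)oxy]methyl}-2,5-dihydrofuran-3-carbaldehyde | O=CC1=C(CO[Si](CC)(CC)CC)C(=O)O[C@@H]1/C=C(/C)I | intermediate
17 | (5R)-4-[(4S)-4-[(tert-butyldimethylsilyl)oxy]-1-hydroxy-6-iodo-3-methylidenehexyl]-5-[(Z)-2-iodoprop-1-en-1-yl]-3-{[(triethylsilyl)oxy]methyl}furan-2(5H)-one (both C8 epimers) | C=C(CC(O)C1=C(CO[Si](CC)(CC)CC)C(=O)O[C@@H]1/C=C(/C)I)[C@H](CCI)O[Si](C)(C)C(C)(C)C | intermediate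
18 | (5R)-4-[(4S)-4-[(tert-butyldimethylsilyl)oxy]-6-iodo-3-methylidenehexanoyl]-5-[(Z)-2-iodoprop-1-en-1-yl]-3-{[(triethylsilyl)oxy]methyl}furan-2(5H)-one | C=C(CC(=O)C1=C(CO[Si](CC)(CC)CC)C(=O)O[C@@H]1/C=C(/C)I)[C@H](CCI)O[Si](C)(C)C(C)(C)C | intermediate
19 | (5R)-4-[(1S,4S)-4-[(tert-butyldimethylsilyl)oxy]-1-hydroxy-6-iodo-3-methylidenehexyl]-5-[(Z)-2-iodoprop-1-en-1-yl]-3-{[(triethylsilyl)oxy]methyl}furan-2(5H)-one | C=C(C[C@H](O)C1=C(CO[Si](CC)(CC)CC)C(=O)O[C@@H]1/C=C(/C)I)[C@H](CCI)O[Si](C)(C)C(C)(C)C | intermediate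
20 | (5R)-4-[(1S,4S)-4-[(tert-butyldimethylsilyl)oxy]-6-iodo-3-methylidene-1-[(triethylsilyl)oxy]hexyl]-5-[(Z)-2-iodoprop-1-en-1-yl]-3-{[(triethylsilyl)oxy]methyl}furan-2(5H)-one | C=C(C[C@H](O[Si](CC)(CC)CC)C1=C(CO[Si](CC)(CC)CC)C(=O)O[C@@H]1/C=C(/C)I)[C@H](CCI)O[Si](C)(C)C(C)(C)C | intermediate
21 | (1S,4Z,6R,8S)-1-[(tert-butyldimethylsilyl)oxy]-8,13-bis[(triethylsilyl)oxy]germacra-4,7(11),10(14)-trien-12,6-olide | C=C1C[C@H](O[Si](CC)(CC)CC)C2=C(CO[Si](CC)(CC)CC)C(=O)O[C@@H]2/C=C(/C)CC[C@@H]1O[Si](C)(C)C(C)(C)C | intermediate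
22 | (1S,4Z,6R,8S)-1-[(tert-butyldimethylsilyl)oxy]-8,13-dihydroxygermacra-4,7(11),10(14)-trien-12,6-olide | C=C1C[C@H](O)C2=C(CO)C(=O)O[C@@H]2/C=C(/C)CC[C@@H]1O[Si](C)(C)C(C)(C)C | intermediate
23 | (1S,4Z,6R,8S)-8,13-diacetoxy-1-[(tert-butyldimethylsilyl)oxy]germacra-4,7(11),10(14)-trien-12,6-olide | C=C1C[C@H](OC(C)=O)C2=C(COC(C)=O)C(=O)O[C@@H]2/C=C(/C)CC[C@@H]1O[Si](C)(C)C(C)(C)C | intermediate
24 | 8α,13-diacetoxy-1α-hydroxygermacra-4,7(11),10(14)-trien-6α,12-olide (1S,4Z,6R,8S) | C=C1C[C@H](OC(C)=O)C2=C(COC(C)=O)C(=O)O[C@@H]2/C=C(/C)CC[C@@H]1O | target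

**Step count and risks**

Total steps: 17. Longest linear sequence: 14 steps (steps 4–17, from but-2-yn-1-ol); the allylsilane branch (steps 1–3) joins at step 10.

Steps most likely to fail:

1. Step 14 (Proposed new method). What may go wrong: intermolecular capture of the C3 radical leading to oligomers, premature reduction or 1,5-hydrogen shift of the C3 radical, or slow ionisation of the allylic lactone C6–O bond by low-valent nickel. Fallback (known two-electron chemistry, no free radical): the route is left at 20. Zinc dust (activated with 1,2-dibromoethane and TMSCl), LiCl, THF, 40 °C should insert only into the primary C3–I bond to give the alkylzinc iodide F1, the alkenyl iodide being inert to zinc. Slow addition of F1 to Pd2(dba)3/P(2-furyl)3 in THF/NMP at 50 °C and 1 mM should then close the ring by intramolecular Negishi coupling at zerovalent palladium, with retention of the Z geometry. The route is rejoined at 21.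

2. Step 7. What may go wrong: isomerisation of the alkenylcopper through the allenolate before trapping (loss of the cis relation between C6 and the ester), and sluggish or O-selective capture of formaldehyde. Fallback: the route is left at 11. After the same cuprate addition the alkenylcopper is quenched with iodine, a fast and geometry-retaining trap, and lactonisation gives (5R)-3-iodo-5-[(Z)-2-iodoprop-1-en-1-yl]-4-vinylfuran-2(5H)-one F2. Iodine–magnesium exchange with iPrMgCl·LiCl in THF at −78 °C should occur only at the carbonyl-activated C11–I bond, the unactivated alkenyl iodide at C4 not exchanging at this temperature. Addition of monomeric formaldehyde to the resulting alkenylmagnesium species rejoins the route at 13.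

3. Step 12. What may go wrong: insufficient catalyst control against the bias of the neighbouring C6 centre, conjugate reduction of the butenolide, or migration of the C10(14) double bond into conjugation by enolisation of ketone 18 before reduction. Fallback (no ketone): the route is left at 17. The two C8 epimers are separated by chromatography; the (8S)-epimer is 19 itself. The (8R)-epimer F3 is inverted by Mitsunobu esterification (chloroacetic acid, PPh3, DIAD, toluene, 0 °C) to the (8S)-chloroacetate F4, which is cleaved with thiourea and NaHCO3 in ethanol at 23 °C, conditions that should spare the butenolide. The route is rejoined at 19.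

**Further compounds**

F1 | step 14 | alkylzinc iodide of 20 (C3–ZnI in place of C3–I): iodo{(3S,6S)-3-[(tert-butyldimethylsilyl)oxy]-6-[(2R)-2-[(Z)-2-iodoprop-1-en-1-yl]-5-oxo-4-{[(triethylsilyl)oxy]methyl}-2,5-dihydrofuran-3-yl]-4-methylidene-6-[(triethylsilyl)oxy]hexyl}zinc | C=C(C[C@H](O[Si](CC)(CC)CC)C1=C(CO[Si](CC)(CC)CC)C(=O)O[C@@H]1/C=C(/C)I)[C@H](CC[Zn]I)O[Si](C)(C)C(C)(C)C
F2 | step 7 | (5R)-3-iodo-5-[(Z)-2-iodoprop-1-en-1-yl]-4-vinylfuran-2(5H)-one | C=CC1=C(I)C(=O)O[C@@H]1/C=C(/C)I
F3 | step 12 | (5R)-4-[(1R,4S)-4-[(tert-butyldimethylsilyl)oxy]-1-hydroxy-6-iodo-3-methylidenehexyl]-5-[(Z)-2-iodoprop-1-en-1-yl]-3-{[(triethylsilyl)oxy]methyl}furan-2(5H)-one | C=C(C[C@@H](O)C1=C(CO[Si](CC)(CC)CC)C(=O)O[C@@H]1/C=C(/C)I)[C@H](CCI)O[Si](C)(C)C(C)(C)C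
F4 | step 12 | (1S,4S)-4-[(tert-butyldimethylsilyl)oxy]-6-iodo-1-[(2R)-2-[(Z)-2-iodoprop-1-en-1-yl]-5-oxo-4-{[(triethylsilyl)oxy]methyl}-2,5-dihydrofuran-3-yl]-3-methylidenehexyl chloroacetate | C=C(C[C@H](OC(=O)CCl)C1=C(CO[Si](CC)(CC)CC)C(=O)O[C@@H]1/C=C(/C)I)[C@H](CCI)O[Si](C)(C)C(C)(C)C
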